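**Strategy.** The route rests on disconnecting the C2–aryl bond of the dihydrofuran ring. In the key step a potassium (3,4,5-trimethoxyphenyl)trifluoroborate is coupled with the C2 ethoxy acetal of a 3a-allyl dihydrobenzofuranone that carries only one defined stereocentre, the quaternary ring-fusion carbon C3a. The step exploits C2 as an O1-bound acetal carbon next to the enolisable C3–H: oxocarbenium and enol ether forms equilibrate, so every C2/C3 isomer should be funnelled into the 2,3-trans, 3-methyl/3a-allyl-cis product under control of C3a. A final Cope rearrangement carries the allyl group suprafacially from C3a to C5 of the six-membered ring and creates the methoxy-bearing quaternary centre.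

Key step: step 7

Assumption: (R,R)-TADDOL is taken to leave open the quinone face that gives the (3aS) cycloadduct of step 4; if the sense of induction proves opposite, (S,S)-TADDOL is used.

Remark: benzofuran numbering (O1, C2, C3, C3a, C4 to C7, C7a) is used throughout. The C3a descriptor changes from S (acetals, enol ether) to R (after arylation) by priority rules only; the spatial arrangement is unchanged.

**Step 1**
Reactants: 1 3,4-dimethoxyphenol; 2 allyl bromide
Product: 3 4-(allyloxy)-1,2-dimethoxybenzene
Conditions: K2CO3, acetone, reflux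
Reagents that add atoms: none
Why: Williamson ether synthesis, the phenoxide displacing bromide from the allylic halide (SN2); no stereocentre is formed.

**Step 2**
Reactants: 3 4-(allyloxy)-1,2-dimethoxybenzene
Product: 4 2-allyl-4,5-dimethoxyphenol
Conditions: PhNEt2, 190 °C
Reagents that add atoms: none
Why: Aromatic Claisen rearrangement ([3,3]) to the less hindered ortho position (not the one flanked by the methoxy group), followed by tautomerisation to the phenol.

**Step 3**
Reactants: 4 2-allyl-4,5-dimethoxyphenol
Product: 5 2-allyl-5-methoxy-1,4-benzoquinone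
Conditions: PhI(OAc)2, MeCN/H2O, 0 °C
Reagents that add atoms: water, O
Why: Oxidative demethylation of a 4-methoxyphenol: the aryloxy-iodane collapses to the C4 oxocarbenium ion, water adds and methanol is lost to give the p-quinone, leaving the allyl group and the second methoxy group untouched.

**Step 4**
Reactants: 5 2-allyl-5-methoxy-1,4-benzoquinone; 6 ethyl prop-1-enyl ether (commercial E/Z mixture)
Product: 7 (3aS)-3a-allyl-2-ethoxy-5-hydroxy-3-methyl-3,3a-dihydro-1-benzofuran-6(2H)-one (mixture of C2 and C3 epimers)
Conditions: TiCl4/Ti(OiPr)4/(R,R)-TADDOL (1:1:2, premixed, 2 equiv Ti), CH2Cl2, −78 to −20 °C; aq. NaHCO3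
Reagents that add atoms: none
Why: Lewis acid-promoted formal [3+2] cycloaddition of a 2-alkoxy-1,4-benzoquinone with an electron-rich alkene: the chiral titanium TADDOLate chelates C4=O and the C5 methoxy group of 5, the enol ether adds through its methyl-bearing carbon to the allyl-substituted C2 on the quinone face left open by the ligand (this sets C3a, the only stereocentre that has to be controlled here), the C1 carbonyl oxygen captures the oxocarbenium ion to close the acetal ring, and chloride removes the methyl group of the resulting O-methyl oxocarbenium unit to leave the 5-hydroxy enone.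

**Step 5**
Reactants: 7 (3aS)-3a-allyl-2-ethoxy-5-hydroxy-3-methyl-3,3a-dihydro-1-benzofuran-6(2H)-one
Product: 8 (3aS)-3a-allyl-2-ethoxy-5-methoxy-3-methyl-3,3a-dihydro-1-benzofuran-6(2H)-one (mixture of C2 and C3 epimers)
Conditions: Me2SO4, K2CO3, acetone, rt
Reagents that add atoms: dimethyl sulfate, COS(=O)(=O)OC
Why: O-Methylation (SN2) of the acidic enol of the 1,2-dicarbonyl unit with a hard methylating agent, which should favour oxygen over C4 and leaves the base-stable acetal intact.

**Step 6**
Reactants: 9 (3,4,5-trimethoxyphenyl)boronic acid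
Product: 10 potassium trifluoro(3,4,5-trimethoxyphenyl)borate
Conditions: KHF2, MeOH/H2O, rt
Reagents that add atoms: potassium hydrogen difluoride, [K+].F[H-]F
Why: Standard conversion of a boronic acid into its trifluoroborate salt by fluoride exchange.

**Step 7**
Reactants: 8 (3aS)-3a-allyl-2-ethoxy-5-methoxy-3-methyl-3,3a-dihydro-1-benzofuran-6(2H)-one; 10 potassium trifluoro(3,4,5-trimethoxyphenyl)borate
Product: 13 (2S,3S,3aR)-3a-allyl-5-methoxy-3-methyl-2-(3,4,5-trimethoxyphenyl)-3,3a-dihydro-1-benzofuran-6(2H)-one, via enol ether 11 (not isolated), via oxocarbenium ion 12 (not isolated)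
Conditions: BF3·OEt2 (3 equiv), MeCN, −20 to 0 °C, 10 added slowly
Reagents that add atoms: none
Why: BF3·OEt2 turns 10 into the aryldifluoroborane and ionises the C2–OEt bond of 8; the C2 oxocarbenium ions of both C3 configurations should interconvert through enol ether 11 by loss and return of the C3 proton (BF3·EtOH as proton shuttle), and the aryl group is then transferred ipso from boron to C2 of the reactive cation 12. The closest known reaction type is the BF3-promoted coupling of potassium organotrifluoroborates with acetals through oxocarbenium ions. No ring is closed; the dihydrofuran ring O1–C2–C3–C3a–C7a is kept (should O1–C2 open transiently, the benzylic ether formed would reclose by 5-exo attack of the enol oxygen to the same trans product). C3 is set by protonation of 11 on the face opposite the C3a allyl group, and C2 by arrival of the aryl group anti to both the C3 methyl and the C3a allyl group, so that every C2/C3 isomer of 8 should converge on the 2,3-trans, 3-methyl/3a-allyl-cis isomer. The step needs C3 equilibration to outrun arylation of the mismatched cation (both of its faces are hindered, and slow addition of 10 keeps the aryl donor scarce) and ipso instead of ortho attack on the arene (the boron-bearing carbon is para to the 4-methoxy group and boron is the leaving group).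

**Step 8**
Reactants: 13 (2S,3S,3aR)-3a-allyl-5-methoxy-3-methyl-2-(3,4,5-trimethoxyphenyl)-3,3a-dihydro-1-benzofuran-6(2H)-one
Product: 14 (2S,3S,5S)-5-allyl-5-methoxy-3-methyl-2-(3,4,5-trimethoxyphenyl)-3,5-dihydro-1-benzofuran-6(2H)-one (CNP0316836.1)
Conditions: PhMe (degassed), 110 °C, sealed tube, stopped at full conversion of 13
Reagents that add atoms: none
Why: Cope rearrangement ([3,3]-sigmatropic): the allyl group migrates suprafacially from C3a to the methoxy-bearing carbon C5 on the same ring face, so the C3a configuration is transferred to C5 (S) while C2 and C3 are untouched, and the product gains the linearly conjugated dienone and loses the congested C3/C3a junction.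

**Compound list**
1 | 3,4-dimethoxyphenol | COc1ccc(O)cc1OC | starting material
2 | allyl bromide (3-bromoprop-1-ene) | C=CCBr | starting material
3 | 4-(allyloxy)-1,2-dimethoxybenzene | C=CCOc1ccc(OC)c(OC)c1 | intermediate
4 | 2-allyl-4,5-dimethoxyphenol | C=CCc1cc(OC)c(OC)cc1O | intermediate
5 | 2-allyl-5-methoxy-1,4-benzoquinone | C=CCC1=CC(=O)C(OC)=CC1=O | intermediate
6 | ethyl prop-1-enyl ether (E/Z mixture) | CC=COCC | starting material
7 | (3aS)-3a-allyl-2-ethoxy-5-hydroxy-3-methyl-3,3a-dihydro-1-benzofuran-6(2H)-one, C2/C3 epimer mixture | C=CC[C@@]12C=C(O)C(=O)C=C1OC(OCC)C2C | intermediate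
8 | (3aS)-3a-allyl-2-ethoxy-5-methoxy-3-methyl-3,3a-dihydro-1-benzofuran-6(2H)-one, C2/C3 epimer mixture | C=CC[C@@]12C=C(OC)C(=O)C=C1OC(OCC)C2C | intermediate
9 | (3,4,5-trimethoxyphenyl)boronic acid | COc1cc(B(O)O)cc(OC)c1OC | starting material
10 | potassium trifluoro(3,4,5-trimethoxyphenyl)borate | COc1cc([B-](F)(F)F)cc(OC)c1OC.[K+] | intermediate
11 | (3aS)-3a-allyl-5-methoxy-3-methyl-1-benzofuran-6(3aH)-one (enol ether) | C=CC[C@@]12C=C(OC)C(=O)C=C1OC=C2C | intermediate (not isolated)
12 | (3S,3aS)-3a-allyl-5-methoxy-3-methyl-6-oxo-3,3a-dihydro-6H-1-benzofuran-1-ium (C2 oxocarbenium ion, methyl cis to allyl) | C=CC[C@@]12C=C(OC)C(=O)C=C1[O+]=C[C@H]2C | intermediate (not isolated)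
13 | (2S,3S,3aR)-3a-allyl-5-methoxy-3-methyl-2-(3,4,5-trimethoxyphenyl)-3,3a-dihydro-1-benzofuran-6(2H)-one | C=CC[C@@]12C=C(OC)C(=O)C=C1O[C@H](c1cc(OC)c(OC)c(OC)c1)[C@H]2C | intermediate
14 | (2S,3S,5S)-5-allyl-5-methoxy-3-methyl-2-(3,4,5-trimethoxyphenyl)-3,5-dihydro-1-benzofuran-6(2H)-one | C=CC[C@]1(OC)C=C2C(=CC1=O)O[C@H](c1cc(OC)c(OC)c(OC)c1)[C@H]2C | target

**Step count.** Total: 8 steps. Longest linear sequence: 7 steps (steps 1 to 5, 7 and 8).

**Steps most likely to fail**

1. Step 7. Equilibration at C3 may be slower than aryl transfer, or the acetal may ionise at the ring oxygen (O1 is a vinylogous carboxylate leaving group), so that the C3 configuration of 8 is carried through unchanged. The Lewis acid may also provoke attack of the allyl alkene on the C2 cation or early sigmatropic shifts. Fallback, from 8 back to 13: ethanol is removed from 8 (PPTS cat., toluene, 80 °C, 4 Å molecular sieves) and the enol ether 11 is isolated. With TfOH (10 mol%) in CH2Cl2 at −40 °C it is protonated at C3 anti to the allyl group, and the cyclic cation is trapped on its open face by 2,6-dimethoxyphenol, whose only free activated position is para to the hydroxyl group (Friedel–Crafts hydroarylation of an enol ether). This should give the phenol (2S,3S,3aR)-3a-allyl-2-(4-hydroxy-3,5-dimethoxyphenyl)-5-methoxy-3-methyl-3,3a-dihydro-1-benzofuran-6(2H)-one F1. O-Methylation (MeI, K2CO3, acetone) returns to 13.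

2. Step 4. The titanium TADDOLate may discriminate poorly between the quinone faces with a small, very reactive enol ether, and attack may stray to the unsubstituted quinone carbons. Fallback, from 5 back to 8: the cycloaddition is run with the achiral promoter TiCl4/Ti(OiPr)4 to give the racemic adduct F2. This is methylated (Me2SO4, K2CO3) to the racemic acetal F3 and heated with PPTS to the racemic enol ether F4, which has a single stereocentre. Chromatography on a chiral stationary phase separates 11 from its antipode F5. PPTS-catalysed addition of ethanol to 11 (CH2Cl2, 0 °C; protonation of C3 anti to the allyl group) gives 8.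

3. Step 8. The allyl group may instead shift to C7, after which enolisation to a phenol is irreversible; prolonged heating may also open 14 by retro-Claisen rearrangement to the allyl aryl ether. Fallback, from 8 back to 14: C7 is blocked. NBS (CH2Cl2, 0 °C) brominates the nucleophilic alpha carbon of the vinylogous ester of 8 to give the 7-bromo acetal F6, and the key step converts it into the 7-bromo analogue F7 of 13. On heating, a shift to C7 can no longer be followed by enolisation and should revert, so the rearrangement should drain into the 7-bromo analogue F8 of 14. Zn dust in AcOH (reductive removal of the alpha bromine of the enone) then gives 14.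

**Further compounds**
F1 | step 7 | (2S,3S,3aR)-3a-allyl-2-(4-hydroxy-3,5-dimethoxyphenyl)-5-methoxy-3-methyl-3,3a-dihydro-1-benzofuran-6(2H)-one | C=CC[C@@]12C=C(OC)C(=O)C=C1O[C@H](c1cc(OC)c(O)c(OC)c1)[C@H]2C
F2 | step 4 | racemic 3a-allyl-2-ethoxy-5-hydroxy-3-methyl-3,3a-dihydro-1-benzofuran-6(2H)-one | C=CCC12C=C(O)C(=O)C=C1OC(OCC)C2C
F3 | step 4 | racemic 3a-allyl-2-ethoxy-5-methoxy-3-methyl-3,3a-dihydro-1-benzofuran-6(2H)-one | C=CCC12C=C(OC)C(=O)C=C1OC(OCC)C2C
F4 | step 4 | racemic 3a-allyl-5-methoxy-3-methyl-1-benzofuran-6(3aH)-one | C=CCC12C=C(OC)C(=O)C=C1OC=C2C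
F5 | step 4 | (3aR)-3a-allyl-5-methoxy-3-methyl-1-benzofuran-6(3aH)-one (antipode of 11) | C=CC[C@]12C=C(OC)C(=O)C=C1OC=C2C
F6 | step 8 | 7-bromo derivative of 8 (3a-allyl-7-bromo-2-ethoxy-5-methoxy-3-methyl-3,3a-dihydro-1-benzofuran-6(2H)-one, allyl face as in 8) | C=CC[C@@]12C=C(OC)C(=O)C(Br)=C1OC(OCC)C2C
F7 | step 8 | 7-bromo derivative of 13 | C=CC[C@@]12C=C(OC)C(=O)C(Br)=C1O[C@H](c1cc(OC)c(OC)c(OC)c1)[C@H]2C
F8 | step 8 | 7-bromo derivative of 14 | C=CC[C@]1(OC)C=C2C(=C(Br)C1=O)O[C@H](c1cc(OC)c(OC)c(OC)c1)[C@H]2C
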